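## Retrosynthetic overview
- The target is a 5-hydroxy-7-methoxy-6-(2-hydroxybenzyl)-2-(4-hydroxyphenyl)flavanone. By the CIP analysis of the given SMILES, C2 is **R**.
- Disconnect the 4'-OH by hydrogenolysis of a benzyl ether (4'-OBn flavanone **6**). Disconnect the pyranone ring by an enantioselective intramolecular oxa-Michael addition of 2'-hydroxychalcone **5**. This forms the C ring last and sets C2.
- Disconnect chalcone **5** by Claisen–Schmidt condensation of acetophenone **4** with 4-benzyloxybenzaldehyde (**3**).
- Disconnect **4** by ortho-hydroxybenzylation (o-quinone methide chemistry) of commercial 2',6'-dihydroxy-4'-methoxyacetophenone (**1**) with salicyl alcohol (**2**). The two ortho positions of **1** are equivalent by symmetry, so only one C-alkylated regioisomer is possible.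

Assumptions (one line each):
- The pseudoenantiomer of the bifunctional thiourea that gives the 2R flavanone is the one used. The sense is checked by [α]D (R-flavanones are dextrorotatory) and chiral HPLC.
- In chalcone **5**, ring closure is assumed to go through the less hindered 6'-OH. Closure through the OH next to the benzyl group would give the 8-benzyl regioisomer, which is disfavoured by sterics with the C2 aryl group.

## Route

**Step 1**
Reactants: **1** 2',6'-dihydroxy-4'-methoxyacetophenone (3 equiv); **2** 2-hydroxybenzyl alcohol (1 equiv)
Product: **4** 1-[2,6-dihydroxy-3-(2-hydroxybenzyl)-4-methoxyphenyl]ethan-1-one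
Conditions: PhB(OH)₂ (1.2 equiv), EtCO₂H (cat.), toluene, 110 °C, Dean–Stark, 12 h
Reagents that add atoms: none (PhB(OH)₂ templates the reaction and leaves no atoms; water is lost)
Why: This is a boronate-templated Friedel–Crafts ortho-hydroxybenzylation via an o-quinone methide. The excess of **1** suppresses dialkylation, and the symmetry of **1** means C3' and C5' give the same product. No stereocentre is formed.

**Step 2**
Reactants: **4**; **3** 4-(benzyloxy)benzaldehyde
Product: **5** (E)-3-(4-benzyloxyphenyl)-1-[2,6-dihydroxy-3-(2-hydroxybenzyl)-4-methoxyphenyl]prop-2-en-1-one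
Conditions: 50% aq. KOH (8 equiv), EtOH, rt, 48 h; then cold 1 M HCl to pH ~4 and immediate chromatography at rt
Reagents that add atoms: none
Why: This is a Claisen–Schmidt (aldol/E1cB) condensation. Excess KOH converts all three phenols to phenolates and still leaves enough enolate for the aldol. The aldehyde has no free OH, so it stays electrophilic. The benzyl ether, OMe and diarylmethane are stable to base. The acidic quench and prompt purification minimise background cyclisation to racemic flavanone.

**Step 3**
Reactant: **5**
Product: **6** (2R)-2-(4-benzyloxyphenyl)-5-hydroxy-6-(2-hydroxybenzyl)-7-methoxychroman-4-one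
Conditions: quinidine- or quinine-derived 9-epi-amino thiourea (Takemoto-type, 20 mol%, pseudoenantiomer giving 2R), toluene, 25 °C, 72 h
Reagents that add atoms: none (the catalyst is not incorporated)
Why: This is an asymmetric intramolecular oxa-Michael (6-endo-trig) addition. The thiourea binds the ketone and the tertiary amine activates the 6'-OH, so C2 is set in the C–O bond-forming step (2R). The nonpolar solvent and neutral conditions suppress racemic background closure and ring-opening, and the free 5-OH, 2''-OH, OMe and OBn are inert.

**Step 4**
Reactant: **6**
Product: **7** (+)-methylphelligrin A, (2R)-5-hydroxy-2-(4-hydroxyphenyl)-6-(2-hydroxybenzyl)-7-methoxychroman-4-one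
Conditions: H₂ (1 atm), 10% Pd/C, EtOAc/MeOH 1:1, rt, 2 h
Reagents that add atoms: none (H₂ only adds hydrogen)
Why: This is a Pd-catalysed hydrogenolysis of the aryl benzyl ether, which releases toluene. The conditions are neutral and mild, so the C2 stereocentre, the ketone, the diarylmethane and the benzylic C2–O bond are untouched. There is no base or acid to cause ring-opening racemisation.

## Final checks
- Structure: **7** has a chroman-4-one with C5-OH, C6-CH₂(2-hydroxyphenyl), C7-OMe and C2-(4-hydroxyphenyl), matching the target SMILES.
- Atom balance: 1 + 2 → 4 + H₂O; 4 + 3 → 5 + H₂O; 5 → 6 (isomerisation); 6 + H₂ → 7 + PhCH₃.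
- Stereochemistry: the only stereocentre (C2, R) is set in Step 3. It is not touched again in Step 4, and the SMILES neighbour order of **6** matches that of **7**.
- Regiochemistry: in **4**, C3' is the ring carbon that becomes C6. The 6'-OH closes the ring and becomes O1, and the 2'-OH becomes the 5-OH.

## Compound list
| No. | Name | SMILES | Role |
|---|---|---|---|
| 1 | 2',6'-Dihydroxy-4'-methoxyacetophenone | CC(=O)c1c(O)cc(OC)cc1O | starting material |
| 2 | 2-Hydroxybenzyl alcohol (salicyl alcohol) | OCc1ccccc1O | starting material |
| 3 | 4-(Benzyloxy)benzaldehyde | O=Cc1ccc(OCc2ccccc2)cc1 | starting material |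
| 4 | 1-[2,6-Dihydroxy-3-(2-hydroxybenzyl)-4-methoxyphenyl]ethanone | CC(=O)c1c(O)c(Cc2ccccc2O)c(OC)cc1O | intermediate |
| 5 | (E)-2'-Hydroxychalcone (4-OBn, 3'-(2-hydroxybenzyl), 4'-OMe, 6'-OH) | O=C(/C=C/c1ccc(OCc2ccccc2)cc1)c1c(O)c(Cc2ccccc2O)c(OC)cc1O | intermediate |
| 6 | (2R)-4'-Benzyloxy-5-hydroxy-6-(2-hydroxybenzyl)-7-methoxyflavanone | COc1cc2c(c(O)c1Cc1ccccc1O)C(=O)C[C@H](c1ccc(OCc3ccccc3)cc1)O2 | intermediate |
| 7 | (+)-Methylphelligrin A | COc1cc2c(c(O)c1Cc1ccccc1O)C(=O)C[C@H](c1ccc(O)cc1)O2 | target |

## Totals
Total steps: 4. Longest linear sequence: 4 (from **1**).

## Three steps most likely to fail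
1. **Step 3 (enantio- and regioselectivity).** Background racemic closure, or closure through the OH next to the benzyl group (8-benzyl isomer), would lower ee and yield.
   - Fallback: cyclise **5** with NaOAc in EtOH at reflux to the racemic flavanone, separate the regioisomers, and resolve **6** by preparative chiral-phase HPLC (Chiralpak). This changes the approach from asymmetric catalysis to resolution.
2. **Step 1 (o-quinone methide alkylation).** Dialkylation, O-alkylation or quinone methide oligomerisation could give low yield.
   - Fallback: mono-iodinate **1** with NIS at C3', then do a Suzuki–Miyaura coupling with a 2-(benzyloxy)benzyl boronate. The extra benzyl ether is removed together with the first one in Step 4.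
3. **Step 2 (Claisen–Schmidt on a tri-phenolate).** Low conversion is possible, and partial cyclisation to racemic flavanone under base would erode the ee downstream.
   - Fallback: protect the three phenols of **4** as MOM ethers, condense with **3** (NaOH, EtOH), then remove the MOM groups with HCl/MeOH to give **5**. This accepts some flavanone formation, to be handled by the Step 3 fallback.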